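The readings are calculated with constants of no real substance; the scatter is artificial.

If you want the yield of a new flask of this series at 12 min, count what is missing as a concentration, not as a percentage.

| flask | substrate | remark | time |
|---|---|---|---|
| east | 0.019 M | run made earlier |  |
| south | 0.30 M | run made earlier |  |
| summer | 0.20 M |  | 12 min |
| midnight | 0.062 M |  | 12 min |
| spring | 0.040 M |  | 12 min |
| winter | 0.12 M |  | 12 min |
| autumn | 0.015 M |  | 12 min |

| east: time / min | east: target / % | south: time / min | south: target / % |
|---|---|---|---|
| 1.00 | 79.4 | 3.00 | 95.5 |
| 2.00 | 78.5 | 6.00 | 96.1 |
| 5.00 | 74.8 | 10.0 | 95.8 |
| 12.0 | 65.9 | 12.0 | 96.9 |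

(readings scatter by 0.5 percentage points)

- the earlier runs were read with a standard deviation of 0.5 percentage points
- a reading or a percentage of target counts all its forms, free or not

- all flasks from highest to lowest amount of target, in percent of the substrate charged, at 12 min (summer / midnight / spring / winter / autumn)
- the amount of target, in percent of the substrate charged of the flask you put first, at 12 min
- the amount of target, in percent of the substrate charged of the flask you put last, at 12 min

Take m, the charge times the share of it not read as target at 12 min; the yield at that time is then one minus m over the charge.

First, which readings must be good? An error in the east reading at 12.0 min passes to autumn multiplied by 1.27, so it stays harmless there. The south reading passes to summer multiplied by 1.50, also harmless, but to autumn multiplied by 20.0, so each end of the series needs its own run. Time matters in the east run, which falls from 79.4 % to 65.9 %, so you must use its reading at the asked time.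

Now the numbers. The east run gives 6.48 mM for the missing concentration, the charge times the share not read as target, and the south run gives 9.30 mM. This quantity moves by a factor of 1.44, far less than the charges of these two runs do, so I order the flasks by charge. I reckon summer at 95.4 % and autumn at 56.8 %.

The forecast gives summer > winter > midnight > spring > autumn, with 95.2 % (93 % to 97 %) and 60 % (55 % to 64 %), on the ground that “Both effects favour the more concentrated flasks”. Its autumn stands above mine, though mine lies inside its range.

The flasks give summer > winter > midnight > spring > autumn, with 95.3 % and 56.7 %.

    substrate ⇌ target (K = 1.00, k = 0.410 s⁻¹)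
    target ⇌ isomer of the product (K = 2.30, k = 4.90 × 10⁻⁴ s⁻¹)
    isomer of the product ⇌ substrate (k = 0.0230 s⁻¹)
    substrate ⇌ dormant form (K = 12.0, k = 0.00580 s⁻¹)
    crystals ⇌ target, rate k5*(cs5 - [target]) while solid is left; crystals form when [target] > cs5 (solubility = 0.940 mM, k = 0.690 s⁻¹)

Autumn's own missing concentration comes to 6.49 mM, which is close to m. As shares of its charge, autumn's figure lumps together 6.17 % substrate, 14.2 % isomer of the product and 22.9 % dormant form. Now take a neighbour of summer charged with 0.050 M. With m, the same reckoning gives it 87.0 %, and the neighbour flask reads 85.9 %, so its missing concentration is 7.05 mM.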